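## Structural features

The target is a monocyclic C20 acid: a cyclopentanone (ring carbons C8–C12) with a saturated seven-carbon carboxyl chain on C8 and a saturated eight-carbon chain on C12 that carries a secondary carbinol at C15. C8, C12 and C11 are three contiguous ring stereocentres (8R, 12R, 11R). The two chains are trans, and the C11 hydroxyl is trans to the C12 chain, so it lies on the face of the C8 chain. C15 (S) is separated from the ring by two methylenes, so no ring centre can control it. The C9 ketone and C11 hydroxyl form a β-ketol: acid or base eliminates water to the C10=C11 enone, the double bond can then migrate toward C8=C12, and C8 is an epimerisable α-carbon. The real difficulty is absolute and trans-relative control at C8/C12 on a five-membered ring, combined with a late, mild entry of the 11-hydroxyl and separate control of C15. The saturated C13–C14 bond helps: no alkene geometry has to survive, and a C13=C14 bond made by olefination can simply be hydrogenated. The feature used is that C8 lies between C9 (the carbonyl carbon) and C12 (which bears C13). With a nitro group on C9, C8=C9 is a Michael acceptor that already holds C1–C7, and C13–C12–C11–C10 is a 1,4-dialdehyde, so the ring closes by forming C8–C12 and C9–C10.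

## Logic of the disconnections

18 ⇐ 17. Only the O–CH3 bond of the C1 ester is cut. A free acid would interfere with the amine catalyst, the phosphonate anion and the borane, whereas the methyl ester is inert throughout and is the only spectator group needed. The forward step must cleave it at neutral pH because of the β-ketol, which points to an esterase.

17 ⇐ 16 ⇐ 15. The C11–O bond is removed by way of the C10–O bond of an epoxide. The 11-hydroxyl is β to the C9 carbonyl, so it can come from conjugate delivery of oxygen to a C10=C11 enone, with the adjacent C12 chain selecting the face. This removes the C11 stereocentre; 15 keeps only C8, C12 and C15. The forward steps must epoxidise on the α face and open the epoxide at C10–O alone without losing the new hydroxyl.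

15 ⇐ 13 ⇐ 12. The C9 carbonyl is traced back to a C9 nitro group, and the C10=C11 alkene to a C9=C10 nitroalkene and then to a C10 hydroxyl. Loss of the C10 hydroxyl gives the C9=C10 nitroalkene first. The unsaturation reaches C10=C11 only after γ-deprotonation at C11, when the nitronate carbon is oxidised, so two steps are planned for this change. The gain is that the two uncontrolled centres C9 and C10 of 12 are erased. The demand is deprotonation at C11 only, oxidation at C9, and no drift of the double bond toward C8=C12.

12 ⇐ 11 ⇐ 10. Two hydrogens across C13–C14 and a hydride at C15 are removed. A C13=C14–C15=O enone is what an olefination at C13 delivers, and the alkenyl/pentyl contrast gives a chiral reducing catalyst something to discriminate. The alkene must be saturated before any nitroalkene or ring enone exists. This removes the C15 stereocentre. The forward steps need a reagent-controlled 1,2-reduction and a hydrogenation that spares the nitro group and the allylic C–O bond.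

10 ⇐ 8 + 9. The C13=C14 bond is cut. The whole C14–C20 chain leaves as 9, which is commercial, and the route becomes convergent. The olefination must be E-selective and mild enough for a β-nitro alcohol next to an α-branched aldehyde.

8 ⇐ 7 ⇐ 4 + 6. The C9–C10 and C8–C12 bonds are cut. This removes the ring and all four ring stereocentres of 8 at once and leaves an achiral nitroalkene and an achiral C4 dialdehyde. The forward step needs one catalyst-controlled C–C bond (C8), an epimerisable C12, and a nitronate that can only close a five-membered ring.

4 ⇐ 1 + 2 and 6 ⇐ 5. The C8=C9 bond of 4 is cut back to an aldehyde and a one-carbon nitro nucleophile, and 6 is unmasked from its cyclic bis-acetal. Both need only that the products are used fresh: 4 as the E isomer, 6 before it oligomerises.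

## Other disconnections considered

Alternative 1: The cut is C7–C8 (enolate alkylation) together with C8–C12, made through a sacrificial C8–C13 bond. In the forward key step Rh2(OAc)4 decomposes the acyclic diazoketone A2, (4R,5E,8S)-1-diazo-4,8-bis(tert-butyldimethylsilyloxy)tridec-5-en-2-one. The rhodium carbenoid at C8 adds to the C12=C13 alkene and gives the bicyclo[3.1.0]hexanone A1. Dissolving-metal cleavage of the C8–C13 bond would then release a regiodefined C8 enolate for alkylation with methyl 7-iodoheptanoate A3.
- In its favour: A1 already carries the C11 oxygen and the C15 carbinol, and C12 is set relative to C11 by addition anti to the silyloxy group. The reductive opening leaves C13 as a methylene, which is exactly the saturation this target has.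
- Against it here: A2 needs two separately made stereocentres and a hazardous diazo transfer or diazomethane step before the ring exists. Two cyclopropane bonds (C8–C13 and C8–C12) compete in the cleavage, and the choice rests on orbital overlap alone. The C8 enolate must be alkylated by an unactivated primary iodide faster than it equilibrates to the C10 enolate, which would expel the C11 silyloxy group.
- Comparison: on structure it is the better plan for C13–C14 and for early placement of the 11-oxygen, since it needs no hydrogenation and no epoxide. The chosen plan is better at C8, because C1–C7 is present from the start and no ketone enolate is alkylated. Mechanistically a metal carbenoid and a strongly reducing opening stand against amine catalysis at room temperature. The two are equal in needing two independent sources of absolute configuration. On step economy the long acyclic preparation of A2 should make it clearly longer.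

Alternative 2: The cuts are C8–C9 and C11–C12, with both chains attached afterwards. In the forward key step (S)-proline catalyses the cross-aldol of two molecules of 6 (C8–C9). Dibenzylammonium trifluoroacetate then drives the intramolecular aldol condensation (C11–C12), and the C9 hydroxyl closes on C6 to give the bicyclic enal lactol A4. The lower chain would enter by conjugate addition of a saturated C13–C20 organocopper reagent to C12 of A4. The extra formyl carbon would be removed by ozonolysis of the derived enol ether to a C11 ketone, and the upper chain would be built by Wittig reaction at the C6 lactol.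
- In its favour: it uses the same C4 feedstock, forms the ring in one operation, sets C8 and the C9 oxygen with the high selectivity expected of a proline aldol, and directs the C12 substituent trans to C8.
- Against it here: 6 has many competing aldol pathways, so the dimerisation is expected to be modest in yield. The oxidation levels are those of the F series (C9 alcohol, C11 ketone), so an E-type target needs reduction at C11, protection of the 11- and 15-hydroxyls, oxidation at C9 and deprotection. The Wittig alkene at C5=C6 must also be hydrogenated.
- Comparison: it is equal in starting from 6 and an aminocatalyst. It is better in avoiding the nitro-to-carbonyl change and the base-sensitive C10=C11 enone, and in making the 11-hydroxyl by ketone reduction and not by a face-selective epoxidation. The chosen plan is better in carrying C1–C7 and the C9 oxidation level from the start and in using no protecting groups. The step counts should be comparable.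

Alternative 3: The cuts are C8–C12, C9–O, C11–O and C15–O. In the forward key step cyclooxygenase removes a hydrogen atom from C13 of (8Z,11Z,14Z)-icosa-8,11,14-trienoic acid A6. Dioxygen adds at C11, the peroxyl radical closes on C9, the C8 radical closes on C12, and a second dioxygen is taken up at C15 to give the hydroperoxy endoperoxide A5. Reduction of the hydroperoxide and isomerisation of the endoperoxide would give A7 (PGE1), whose C13=C14 bond would be hydrogenated.
- In its favour: every stereocentre comes from an achiral acid in one step, with no protecting groups and the fewest operations.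
- Against it here: it depends on an enzyme preparation that inactivates itself during turnover and on a costly substrate. A5 is a labile peroxide. The endoperoxide can isomerise in more than one direction or fragment. The last hydrogenation has to be done on a β-ketol.
- Comparison: it is clearly the better plan on step economy and at least equal on stereocontrol. The chosen plan is better in material throughput, in stable intermediates that can be purified, and in independence from biological material. Both end with an enzyme.

Key step: step 3

Assumption: C9 and C10 of 8, 10, 11 and 12 are carried as a mixture of epimers (the all-trans isomer is expected to dominate) and are written without configuration, because both centres become trigonal in steps 7 and 8.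

## Route

Step 1
Reactants: 1 methyl 8-oxooctanoate; 2 nitromethane
Product: 4 methyl (E)-9-nitronon-8-enoate, via methyl 8-hydroxy-9-nitrononanoate 3 (not isolated)
Conditions: MeNO2 (excess), Et3N, rt; evaporate; MsCl, Et3N, CH2Cl2, 0 °C
Reagents that add atoms: none
Why: Henry (nitroaldol) addition of the nitromethane anion to the aldehyde, then mesylation and E1cB elimination, should give the conjugated E-nitroalkene; the methyl ester is inert to amine bases.

Step 2
Reactants: 5 2,5-dimethoxytetrahydrofuran
Product: 6 succinaldehyde
Conditions: H2O, 90 °C; MeOH/H2O distilled off; extracted into CH2Cl2, used at once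
Reagents that add atoms: water, O
Why: Hydrolysis of the cyclic bis-acetal releases the 1,4-dialdehyde; distilling off methanol drives the equilibrium, and immediate use limits oligomerisation.

Step 3
Reactants: 6 succinaldehyde (excess); 4 methyl (E)-9-nitronon-8-enoate
Product: 8 methyl 7-[(1R,2S)-2-formyl-4-hydroxy-5-nitrocyclopentyl]heptanoate, via methyl (8R,9R)-9-formyl-8-(nitromethyl)-11-oxoundecanoate 7 (not isolated)
Conditions: (S)-2-[diphenyl(trimethylsilyloxy)methyl]pyrrolidine (10 mol %), 4-nitrophenol (10 mol %), MeCN, rt; then iPr2NEt, 0 °C
Reagents that add atoms: none
Why: The secondary amine condenses with one formyl group of 6 to an E-enamine whose diphenyl(trimethylsilyloxy)methyl arm blocks one face; the open face of enamine carbon C12 adds to C8 of 4 through an acyclic synclinal transition state, and hydrolysis of the iminium releases the syn γ-nitro dialdehyde 7 and the catalyst. The closest known reaction type is the diarylprolinol silyl ether-catalysed Michael addition of aldehydes to nitroalkenes run in tandem with an intramolecular Henry reaction, a formal [3+2] cyclopentane annulation. On addition of iPr2NEt the C9 nitronate attacks the C10 aldehyde in a 5-(enolexo)-exo-trig closure that forms C9–C10 and the only ring. C8 is set by the catalyst alone, the S catalyst giving the sense required by the target. C12 is formed cis to the C8 chain but lies α to a formyl group and should be epimerised by the amine to the more stable trans isomer. C9 and C10 form under reversible nitroaldol conditions and should settle mainly all-trans; their configuration is immaterial. The step needs chemoselectivity between the two formyl groups and against self-aldolisation of 6: the high electrophilicity of the nitroalkene, the excess of 6 and the weak acid co-catalyst favour the cross-Michael path, and the nitronate can reach only C10 through a five-membered transition state, since attack on C13 would need a four-membered ring.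

Step 4
Reactants: 8 methyl 7-[(1R,2S)-2-formyl-4-hydroxy-5-nitrocyclopentyl]heptanoate; 9 dimethyl (2-oxoheptyl)phosphonate
Product: 10 methyl 7-[(1R,2R)-4-hydroxy-5-nitro-2-[(1E)-3-oxooct-1-en-1-yl]cyclopentyl]heptanoate
Conditions: LiCl, iPr2NEt, MeCN, 0 °C → rt
Reagents that add atoms: none
Why: Horner–Wadsworth–Emmons olefination with a lithium-chelated β-keto phosphonate under amine base should give the E-enone; the base is too weak to dehydrate the β-nitro alcohol, and the aldehyde is already in its stable trans arrangement.

Step 5
Reactants: 10 methyl 7-[(1R,2R)-4-hydroxy-5-nitro-2-[(1E)-3-oxooct-1-en-1-yl]cyclopentyl]heptanoate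
Product: 11 methyl 7-[(1R,2R)-4-hydroxy-2-[(1E,3S)-3-hydroxyoct-1-en-1-yl]-5-nitrocyclopentyl]heptanoate
Conditions: (R)-1-methyl-3,3-diphenyltetrahydro-1H,3H-pyrrolo[1,2-c][1,3,2]oxazaborole (20 mol %), catecholborane (excess), toluene–CH2Cl2, −78 °C; MeOH quench
Reagents that add atoms: none
Why: Corey–Bakshi–Shibata reduction: the ketone binds the ring boron with its larger alkenyl arm away from the catalyst and hydride is delivered within the complex, which with the R catalyst should give 15S under pure reagent control; catecholborane favours 1,2-reduction and leaves the nitro and ester groups alone.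

Step 6
Reactants: 11 methyl 7-[(1R,2R)-4-hydroxy-2-[(1E,3S)-3-hydroxyoct-1-en-1-yl]-5-nitrocyclopentyl]heptanoate
Product: 12 methyl 7-[(1R,2S)-4-hydroxy-2-[(3S)-3-hydroxyoctyl]-5-nitrocyclopentyl]heptanoate
Conditions: H2 (1 atm), RhCl(PPh3)3 (5 mol %), toluene–EtOH, rt
Reagents that add atoms: none
Why: Homogeneous hydrogenation with RhCl(PPh3)3 reduces the unhindered disubstituted alkene without touching the secondary nitro group or the ester and without hydrogenolysis of the allylic C–O bond; no stereocentre is formed or affected.

Step 7
Reactants: 12 methyl 7-[(1R,2S)-4-hydroxy-2-[(3S)-3-hydroxyoctyl]-5-nitrocyclopentyl]heptanoate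
Product: 13 methyl 7-[(1R,5S)-5-[(3S)-3-hydroxyoctyl]-2-nitrocyclopent-2-en-1-yl]heptanoate
Conditions: acidic Al2O3, ClCH2CH2Cl, 60 °C
Reagents that add atoms: none
Why: Dehydration of a β-nitro alcohol on alumina (E1cB through the aci-nitro form) should give the conjugated C9=C10 nitroalkene from every C9/C10 epimer; the C15 carbinol has no acidifying neighbour and stays, and C8 is not touched.

Step 8
Reactants: 13 methyl 7-[(1R,5S)-5-[(3S)-3-hydroxyoctyl]-2-nitrocyclopent-2-en-1-yl]heptanoate
Product: 15 methyl 7-[(1R,2S)-2-[(3S)-3-hydroxyoctyl]-5-oxocyclopent-3-en-1-yl]heptanoate, via allylic nitro isomer 14 (not isolated)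
Conditions: DABCO (2 equiv), O2 (1 atm), MeCN, 0 °C → rt
Reagents that add atoms: dioxygen, O=O
Why: The amine removes the γ-hydrogen at C11 (the C8 hydrogen is not activated) to give a dienyl nitronate in equilibrium with 14, and dioxygen oxidises the nitronate carbon C9 to the carbonyl with loss of nitrite (oxidative Nef reaction), which leaves the C10=C11 enone; the trans arrangement at C8/C12 is the stable one.

Step 9
Reactants: 15 methyl 7-[(1R,2S)-2-[(3S)-3-hydroxyoctyl]-5-oxocyclopent-3-en-1-yl]heptanoate
Product: 16 methyl 7-[(1S,2R,3R,5S)-2-[(3S)-3-hydroxyoctyl]-4-oxo-6-oxabicyclo[3.1.0]hexan-3-yl]heptanoate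
Conditions: 30% H2O2, KOH (0.2 equiv), MeOH, −40 → −20 °C
Reagents that add atoms: hydrogen peroxide, OO
Why: Weitz–Scheffer nucleophilic epoxidation: hydroperoxide should add to C11 on the face away from the adjacent C12 chain and the enolate closes on the same face to the 10α,11α-epoxide; the low temperature holds back base-induced double-bond migration.

Step 10
Reactants: 16 methyl 7-[(1S,2R,3R,5S)-2-[(3S)-3-hydroxyoctyl]-4-oxo-6-oxabicyclo[3.1.0]hexan-3-yl]heptanoate
Product: 17 methyl 7-[(1R,2R,3R)-3-hydroxy-2-[(3S)-3-hydroxyoctyl]-5-oxocyclopentyl]heptanoate
Conditions: Zn, NH4Cl, MeOH–H2O, 0 °C → rt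
Reagents that add atoms: none
Why: Electron transfer to the carbonyl of the α,β-epoxy ketone cleaves the C10–O bond and leaves the C11–O bond, so the 11α configuration is kept; the nearly neutral buffer avoids β-elimination of the new ketol.

Step 11
Reactants: 17 methyl 7-[(1R,2R,3R)-3-hydroxy-2-[(3S)-3-hydroxyoctyl]-5-oxocyclopentyl]heptanoate
Product: 18 7-[(1R,2R,3R)-3-hydroxy-2-[(3S)-3-hydroxyoctyl]-5-oxocyclopentyl]heptanoic acid
Conditions: porcine liver esterase, pH 7 phosphate buffer–acetone, 30 °C
Reagents that add atoms: water, O
Why: Enzymatic hydrolysis of the unhindered terminal methyl ester at neutral pH avoids the dehydration of the β-ketol and the C8 epimerisation that hydroxide would cause.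

## Compound list

1 | methyl 8-oxooctanoate | COC(=O)CCCCCCC=O | starting material
2 | nitromethane | C[N+](=O)[O-] | starting material
3 | methyl 8-hydroxy-9-nitrononanoate (racemic) | COC(=O)CCCCCCC(O)C[N+](=O)[O-] | intermediate
4 | methyl (E)-9-nitronon-8-enoate | COC(=O)CCCCCC/C=C/[N+](=O)[O-] | intermediate
5 | 2,5-dimethoxytetrahydrofuran (isomer mixture) | COC1CCC(OC)O1 | starting material
6 | succinaldehyde | O=CCCC=O | intermediate
7 | methyl (8R,9R)-9-formyl-8-(nitromethyl)-11-oxoundecanoate | COC(=O)CCCCCC[C@@H](C[N+](=O)[O-])[C@H](C=O)CC=O | intermediate
8 | methyl 7-[(1R,2S)-2-formyl-4-hydroxy-5-nitrocyclopentyl]heptanoate (C4/C5 epimers) | O=C[C@H]1CC(O)C([N+](=O)[O-])[C@@H]1CCCCCCC(=O)OC | intermediate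
9 | dimethyl (2-oxoheptyl)phosphonate | CCCCCC(=O)CP(=O)(OC)OC | starting material
10 | methyl 7-[(1R,2R)-4-hydroxy-5-nitro-2-[(1E)-3-oxooct-1-en-1-yl]cyclopentyl]heptanoate | CCCCCC(=O)/C=C/[C@H]1CC(O)C([N+](=O)[O-])[C@@H]1CCCCCCC(=O)OC | intermediate
11 | methyl 7-[(1R,2R)-4-hydroxy-2-[(1E,3S)-3-hydroxyoct-1-en-1-yl]-5-nitrocyclopentyl]heptanoate | CCCCC[C@H](O)/C=C/[C@H]1CC(O)C([N+](=O)[O-])[C@@H]1CCCCCCC(=O)OC | intermediate
12 | methyl 7-[(1R,2S)-4-hydroxy-2-[(3S)-3-hydroxyoctyl]-5-nitrocyclopentyl]heptanoate | CCCCC[C@H](O)CC[C@H]1CC(O)C([N+](=O)[O-])[C@@H]1CCCCCCC(=O)OC | intermediate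
13 | methyl 7-[(1R,5S)-5-[(3S)-3-hydroxyoctyl]-2-nitrocyclopent-2-en-1-yl]heptanoate | CCCCC[C@H](O)CC[C@H]1CC=C([N+](=O)[O-])[C@@H]1CCCCCCC(=O)OC | intermediate
14 | methyl 7-[(1R,5S)-5-[(3S)-3-hydroxyoctyl]-2-nitrocyclopent-3-en-1-yl]heptanoate (C2 epimers, in equilibrium with its nitronate) | CCCCC[C@H](O)CC[C@H]1C=CC([N+](=O)[O-])[C@@H]1CCCCCCC(=O)OC | intermediate
15 | methyl 7-[(1R,2S)-2-[(3S)-3-hydroxyoctyl]-5-oxocyclopent-3-en-1-yl]heptanoate | CCCCC[C@H](O)CC[C@H]1C=CC(=O)[C@@H]1CCCCCCC(=O)OC | intermediate
16 | methyl 7-[(1S,2R,3R,5S)-2-[(3S)-3-hydroxyoctyl]-4-oxo-6-oxabicyclo[3.1.0]hexan-3-yl]heptanoate | CCCCC[C@H](O)CC[C@H]1[C@@H]2O[C@@H]2C(=O)[C@@H]1CCCCCCC(=O)OC | intermediate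
17 | methyl 7-[(1R,2R,3R)-3-hydroxy-2-[(3S)-3-hydroxyoctyl]-5-oxocyclopentyl]heptanoate | CCCCC[C@H](O)CC[C@H]1[C@H](O)CC(=O)[C@@H]1CCCCCCC(=O)OC | intermediate
18 | 7-[(1R,2R,3R)-3-hydroxy-2-[(3S)-3-hydroxyoctyl]-5-oxocyclopentyl]heptanoic acid (13,14-dihydro-PGE1) | CCCCC[C@H](O)CC[C@H]1[C@H](O)CC(=O)[C@@H]1CCCCCCC(=O)O | target

## Step count and least certain steps

Total: 11 steps. Longest linear sequence: 10 steps (steps 1 and 3–11, from 1); step 2 is a one-step branch.

Step 3 (key step). The most likely failure is self-aldolisation and oligomerisation of the dialdehyde, which would consume donor and catalyst faster than the cross-Michael addition; incomplete equilibration at C12 is a second possibility. The fallback separates donor reactivity from the second formyl group. It sets out from 4, to which commercial pent-4-enal is added under the same amine catalysis to give methyl (8R,9R)-9-formyl-8-(nitromethyl)dodec-11-enoate F1. Ozonolysis of the terminal alkene (O3, CH2Cl2–MeOH, −78 °C; Me2S) unmasks the second aldehyde to give 7, and iPr2NEt closes the ring, so the route is rejoined at 8.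

Step 8. The most likely failure is over-isomerisation once the enone has formed: the amine could move the double bond toward the tetrasubstituted C8=C12 position and epimerise C8. Slow oxidation of the nitronate would lengthen that exposure. The fallback sets out from 13 and uses DABCO in degassed MeCN under argon to stop at 14, which is isolated. The nitronate of 14 (NaOMe, MeOH, 0 °C) is then added to aqueous TiCl3 buffered with NH4OAc (reductive Nef reaction through the imine), and the route is rejoined at 15 without dioxygen and with only brief contact between enone and base.

Step 9. The most likely failure is poor facial selectivity of the hydroperoxide addition, because the flexible saturated C12 chain may shield the β face only moderately; base-induced isomerisation of 15 may compete. The fallback replaces oxygen delivery by boron delivery and bypasses 16 and step 10. It sets out from 15, which undergoes conjugate borylation with bis(pinacolato)diboron (CuCl, NaOtBu, bis(2-diphenylphosphinophenyl) ether, THF–MeOH, rt). The bulky boryl-copper species should add anti to the C12 chain and give methyl 7-[(1R,2S,3R)-2-[(3S)-3-hydroxyoctyl]-5-oxo-3-(4,4,5,5-tetramethyl-1,3,2-dioxaborolan-2-yl)cyclopentyl]heptanoate F2. Oxidation of the C–B bond with retention (NaBO3·4H2O, THF–H2O, rt) rejoins the route at 17.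

Step 5. The most likely failure is insufficient facial discrimination at C15, or slowing of the catalyst through binding of the free C10 hydroxyl and the nitro group. The fallback gives up reagent control. It sets out from 10, which is reduced with NaBH4/CeCl3·7H2O (Luche reduction) to 11 and its epimer methyl 7-[(1R,2R)-4-hydroxy-2-[(1E,3R)-3-hydroxyoct-1-en-1-yl]-5-nitrocyclopentyl]heptanoate F3. The epimers are separated by chromatography, and F3 is recycled to 10 by allylic oxidation with MnO2. The route is rejoined at 11.

Step 6. The most likely failure is isomerisation of the allylic alcohol to the C15 ketone by a rhodium hydride, or incomplete conversion. The fallback uses a metal-free reduction: it sets out from 11 and uses diimide generated from 2-nitrobenzenesulfonohydrazide and Et3N in CH2Cl2. The concerted syn transfer of two hydrogens cannot isomerise the alcohol and leaves the nitro group alone. The route is rejoined at 12, and no new compound is made.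

## Further compounds

F1 | step 3 | methyl (8R,9R)-9-formyl-8-(nitromethyl)dodec-11-enoate | COC(=O)CCCCCC[C@@H](C[N+](=O)[O-])[C@H](C=O)CC=C
F0 | step 8 | none | none
F2 | step 9 | methyl 7-[(1R,2S,3R)-2-[(3S)-3-hydroxyoctyl]-5-oxo-3-(4,4,5,5-tetramethyl-1,3,2-dioxaborolan-2-yl)cyclopentyl]heptanoate | CCCCC[C@H](O)CC[C@H]1[C@H](B2OC(C)(C)C(C)(C)O2)CC(=O)[C@@H]1CCCCCCC(=O)OC
F3 | step 5 | methyl 7-[(1R,2R)-4-hydroxy-2-[(1E,3R)-3-hydroxyoct-1-en-1-yl]-5-nitrocyclopentyl]heptanoate | CCCCC[C@@H](O)/C=C/[C@H]1CC(O)C([N+](=O)[O-])[C@@H]1CCCCCCC(=O)OC
F0 | step 6 | none | none
A1 | alternative 1 | (1S,4R,5R,6R)-4-(tert-butyldimethylsilyloxy)-6-[(2S)-2-(tert-butyldimethylsilyloxy)heptyl]bicyclo[3.1.0]hexan-2-one | CCCCC[C@H](O[Si](C)(C)C(C)(C)C)C[C@@H]1[C@H]2[C@H](O[Si](C)(C)C(C)(C)C)CC(=O)[C@@H]12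
A2 | alternative 1 | (4R,5E,8S)-1-diazo-4,8-bis(tert-butyldimethylsilyloxy)tridec-5-en-2-one | CCCCC[C@H](O[Si](C)(C)C(C)(C)C)C/C=C/[C@H](O[Si](C)(C)C(C)(C)C)CC(=O)C=[N+]=[N-]
A3 | alternative 1 | methyl 7-iodoheptanoate | COC(=O)CCCCCCI
A4 | alternative 2 | (3aR,6aS)-2-hydroxy-3,3a,6,6a-tetrahydro-2H-cyclopenta[b]furan-5-carbaldehyde | O=CC1=C[C@H]2CC(O)O[C@H]2C1
A5 | alternative 3 | (13E,15S)-15-hydroperoxy-9α,11α-epidioxyprost-13-enoic acid (prostaglandin G1) | CCCCC[C@H](OO)/C=C/[C@H]1[C@H]2C[C@H](OO2)[C@@H]1CCCCCCC(=O)O
A6 | alternative 3 | (8Z,11Z,14Z)-icosa-8,11,14-trienoic acid | CCCCC/C=C\C/C=C\C/C=C\CCCCCCC(=O)O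
A7 | alternative 3 | 7-[(1R,2R,3R)-3-hydroxy-2-[(1E,3S)-3-hydroxyoct-1-en-1-yl]-5-oxocyclopentyl]heptanoic acid (PGE1) | CCCCC[C@H](O)/C=C/[C@H]1[C@H](O)CC(=O)[C@@H]1CCCCCCC(=O)O
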